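**Plan**

- Cuts, in retrosynthetic order: the two acetates, C9–C11 (side chain), C8–C17 (hydroxymethyl), C2–C3 (ring A, metathesis), and in one operation C1–C10 and C4–C5.
- Enabling feature: C5 and the quaternary C10 (bearing the C20 methyl) of the trans ring fusion are the β- and α-carbons of a 2-methylcyclohex-2-enone that is ring B (C9 = carbonyl). C7 of that ring can carry an oxygen that is expelled later to leave the C7–C8 unsaturation.
- Forward: ring B comes from (R)-carvone (isopropenyl → silyloxy). A Mukaiyama–Michael addition/enolate allylation puts the C4 unit on C5 and C1–C2 on C10 without closing a ring, and ring A then closes by metathesis.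
- Then the C7 silyloxy group is eliminated, C17 is added at C8, and the separately made C11–C16 chain is added to C9. An oxidative and then a reductive allylic transposition give the C7–C8 alkene and H-9, and acetylation ends the route.
- Stereochemistry: the carvone centre (C7) directs C5 (anti), and C5 directs C10 (anti). The ring fusion steers hydride to C7, and the 7α-diazene delivers H to C9α. The 13E geometry comes from syn-carboalumination.

Key step: step 4

Remark: ring carbons of all intermediates carry labdane numbers (C1–C20), and β is the face of the C10 methyl. The target SMILES encodes the normal series (5S,9R,10S,13E). Compounds 7, 8 and 20 are bought.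

**Route**

Step 1
Reactants: 1 (R)-(−)-carvone
Product: 4 (R)-5-acetoxy-2-methylcyclohex-2-en-1-one, via methoxy hydroperoxide 2 (not isolated), via peracetate 3 (not isolated)
Conditions: O3, CH2Cl2/MeOH, −78 °C (TLC control); then Ac2O, Et3N, DMAP (cat.), −78 °C → rt
Reagents that add atoms: ozone, [O-][O+]=O; methanol, CO
Why: Criegee ozonolysis–rearrangement, in which the electron-rich isopropenyl alkene is ozonised in preference to the enone, methanol traps the carbonyl oxide, and the peracetate rearranges with retentive migration of the ring carbon (acetate then demethylates the dioxacarbenium ion), so the carvone stereocentre becomes the acetoxy carbon.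

Step 2
Reactants: 4 (R)-5-acetoxy-2-methylcyclohex-2-en-1-one
Product: 5 (R)-5-hydroxy-2-methylcyclohex-2-en-1-one
Conditions: K2CO3 (0.2 equiv), MeOH, 0 °C, short reaction time
Reagents that add atoms: none
Why: Base-catalysed transesterification (methanolysis) at 0 °C should free the alcohol before β-elimination toward the dienone can compete, and the stereocentre is not touched.

Step 3
Reactants: 5 (R)-5-hydroxy-2-methylcyclohex-2-en-1-one
Product: 6 (R)-5-(tert-butyldimethylsilyloxy)-2-methylcyclohex-2-en-1-one
Conditions: TBSCl, imidazole, DMF, rt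
Reagents that add atoms: tert-butyldimethylsilyl chloride, CC(C)(C)[Si](C)(C)Cl
Why: Imidazole-promoted silylation of the secondary alcohol gives the bulky C7 substituent that will shield the α face of the enone.

Step 4
Reactants: 6 (R)-5-(tert-butyldimethylsilyloxy)-2-methylcyclohex-2-en-1-one; 7 1-methoxy-2-methyl-1-(trimethylsilyloxy)prop-1-ene; 8 allyl iodide
Product: 11 methyl 2-[(1R,2S,5R)-2-allyl-5-(tert-butyldimethylsilyloxy)-2-methyl-3-oxocyclohexyl]-2-methylpropanoate, via silyl enol ether 9 (not isolated), via sulfonium enolate 10 (not isolated)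
Conditions: 7 (1.3 equiv), Me3SiOTf (5 mol %), CH2Cl2, −78 °C; Et3N (0.1 equiv), evaporate under high vacuum; THF, tris(dimethylamino)sulfonium difluorotrimethylsilicate (1.1 equiv), −78 → −30 °C; 8 (3 equiv), −78 → −20 °C
Reagents that add atoms: none
Why: Me3SiOTf silylates the enone carbonyl and the tetrasubstituted ketene acetal carbon (the future C4) attacks the β-carbon C5 in a Mukaiyama–Michael addition; silyl transfer regenerates the catalyst and leaves trimethylsilyl enol ether 9 with the enol double bond fixed between C9 and C10. The attack is axial on the half-chair enone from the face anti to the C7 silyloxy group, which sets C5. Fluoride then removes only the trimethylsilyl group (the alkyl TBS ether and the methyl ester are untouched, which is why fluoride is used and not an alkyllithium), and the metal-free enolate 10 is C-allylated by allyl iodide, the closest known reaction type being the fluoride-mediated regiospecific alkylation of silyl enol ethers. Allylic 1,2-strain with the C10 methyl forces the bulky C5 substituent pseudoaxial, so allyl iodide enters C10 axially from the opposite (α) face, which sets the quaternary centre with the methyl β and trans to H-5. No ring closes; the step needs 1,4- over 1,2-addition, two consecutive anti additions, and alkylation at C10 instead of C8 or oxygen. These are secured respectively by the silyl-activated soft manifold, by the C7 centre relayed through C5, and by the regiodefined silyl enol ether with a soft allylic iodide.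

Step 5
Reactants: 11 methyl 2-[(1R,2S,5R)-2-allyl-5-(tert-butyldimethylsilyloxy)-2-methyl-3-oxocyclohexyl]-2-methylpropanoate
Product: 12 2-allyl-5-(tert-butyldimethylsilyloxy)-3-(1-hydroxy-2-methylpropan-2-yl)-2-methylcyclohexan-1-ol (ring centres as in 11; C9 carbinol as an epimer mixture)
Conditions: LiAlH4, THF, 0 °C
Reagents that add atoms: none
Why: Hydride reduction of ester and ketone together avoids a chemoselectivity problem; the uncontrolled carbinol centre is erased again in step 6.

Step 6
Reactants: 12 the diol from step 5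
Product: 13 2-[2-allyl-5-(tert-butyldimethylsilyloxy)-2-methyl-3-oxocyclohexyl]-2-methylpropanal (ring centres as in 11)
Conditions: Dess–Martin periodinane (2.5 equiv), pyridine, CH2Cl2, 0 °C → rt
Reagents that add atoms: none
Why: Dess–Martin oxidation of both alcohols under buffered, non-basic conditions keeps the β-silyloxy ketone from eliminating, and the aldehyde formed has no α-hydrogen.

Step 7
Reactants: 13 the keto aldehyde from step 6
Product: 14 2-allyl-5-(tert-butyldimethylsilyloxy)-2-methyl-3-(2-methylbut-3-en-2-yl)cyclohexan-1-one (ring centres as in 11)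
Conditions: Ph3PCH3Br, KN(SiMe3)2 (1.2 equiv ylide), THF, −78 → 0 °C
Reagents that add atoms: methyltriphenylphosphonium bromide, C[P+](c1ccccc1)(c1ccccc1)c1ccccc1.[Br-]
Why: Wittig methylenation should be chemoselective for the aldehyde because the ketone is flanked by the quaternary C10, and the low temperature limits enolisation toward C8.

Step 8
Reactants: 14 the diene ketone from step 7
Product: 15 (3R,4aS,8aS)-3-(tert-butyldimethylsilyloxy)-5,5,8a-trimethyl-3,4,4a,5,8,8a-hexahydronaphthalen-1(2H)-one (labdane C2=C3 alkene, C9 ketone, 7α-silyloxy)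
Conditions: second-generation Grubbs catalyst, (H2IMes)(PCy3)Cl2Ru=CHPh (5 mol %), CH2Cl2 (5 mM), 40 °C
Reagents that add atoms: none
Why: Ring-closing metathesis of the allyl and 1,1-dimethylallyl groups, which sit trans-diequatorial on ring B, closes the six-membered ring A at C2=C3 and gives the trans-fused decalin with loss of ethene.

Step 9
Reactants: 15 the octalone from step 8
Product: 16 (3R,4aS,8aS)-3-(tert-butyldimethylsilyloxy)-5,5,8a-trimethyl-3,4,4a,5,6,7,8,8a-octahydronaphthalen-1(2H)-one
Conditions: H2 (1 atm), Pd/C (10 wt %), EtOAc, rt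
Reagents that add atoms: none
Why: Heterogeneous catalytic hydrogenation saturates the cis-disubstituted C2=C3 alkene while the ketone and the silyl ether are inert.

Step 10
Reactants: 16 the saturated silyloxy ketone from step 9
Product: 17 (4aS,8aS)-5,5,8a-trimethyl-4a,5,6,7,8,8a-hexahydronaphthalen-1(4H)-one (labdane C7=C8–C9=O enone)
Conditions: DBU (2 equiv), CH2Cl2, rt → 40 °C
Reagents that add atoms: none
Why: E1cB β-elimination of silanolate from the C8 enolate gives the conjugated enone and removes the C7 stereocentre once it has done its work.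

Step 11
Reactants: 17 the enone from step 10
Product: 18 (4aS,8aS)-2-(hydroxymethyl)-5,5,8a-trimethyl-4a,5,6,7,8,8a-hexahydronaphthalen-1(4H)-one
Conditions: aq. HCHO (37 %), PBu3 (20 mol %), CHCl3/MeOH, rt
Reagents that add atoms: formaldehyde, C=O
Why: Morita–Baylis–Hillman hydroxymethylation, in which the phosphine adds to C7, the resulting C8 enolate adds to formaldehyde and the phosphine is expelled, places C17 on C8.

Step 12
Reactants: 18 the hydroxymethyl enone from step 11
Product: 19 (4aS,8aS)-2-[(tert-butyldiphenylsilyloxy)methyl]-5,5,8a-trimethyl-4a,5,6,7,8,8a-hexahydronaphthalen-1(4H)-one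
Conditions: TBDPSCl, imidazole, CH2Cl2, rt
Reagents that add atoms: tert-butyldiphenylsilyl chloride, CC(C)(C)[Si](Cl)(c1ccccc1)c1ccccc1
Why: Silylation masks the C17 hydroxyl against the organolithium of step 17 and the chromium oxidant of step 18.

Step 13
Reactants: 20 4-(tert-butyldimethylsilyloxy)but-1-yne
Product: 23 (E)-5-(tert-butyldimethylsilyloxy)-3-methylpent-2-en-1-ol, via alkenylalane 21 (not isolated), via lithium alanate 22 (not isolated)
Conditions: AlMe3 (2 equiv), Cp2ZrCl2 (25 mol %), CH2Cl2, 0 °C → rt; then n-BuLi, THF, −78 → 0 °C; (CH2O)n, rt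
Reagents that add atoms: trimethylaluminium, C[Al](C)C; formaldehyde (from paraformaldehyde), C=O
Why: Zirconium-catalysed Negishi carboalumination adds methyl and aluminium syn with the metal on the terminal carbon, and the alanate is hydroxymethylated with retention, which fixes the 13E geometry.

Step 14
Reactants: 23 (E)-5-(tert-butyldimethylsilyloxy)-3-methylpent-2-en-1-ol
Product: 24 (E)-1-(tert-butyldiphenylsilyloxy)-5-(tert-butyldimethylsilyloxy)-3-methylpent-2-ene
Conditions: TBDPSCl, imidazole, CH2Cl2, rt
Reagents that add atoms: tert-butyldiphenylsilyl chloride, CC(C)(C)[Si](Cl)(c1ccccc1)c1ccccc1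
Why: Silylation of the allylic alcohol installs the C15 protecting group that is to last until step 21.

Step 15
Reactants: 24 the bis-silyl ether from step 14
Product: 25 (E)-5-(tert-butyldiphenylsilyloxy)-3-methylpent-3-en-1-ol
Conditions: PPTS (0.2 equiv), EtOH, 50 °C
Reagents that add atoms: none
Why: Acid-catalysed ethanolysis (selective desilylation) removes the primary alkyl TBS ether much faster than the TBDPS ether.

Step 16
Reactants: 25 (E)-5-(tert-butyldiphenylsilyloxy)-3-methylpent-3-en-1-ol
Product: 26 (E)-tert-butyl[(5-iodo-3-methylpent-2-en-1-yl)oxy]diphenylsilane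
Conditions: I2, PPh3, imidazole, CH2Cl2, 0 °C → rt
Reagents that add atoms: iodine, II
Why: Appel-type iodination (phosphonium activation, then SN2 by iodide) converts the primary homoallylic alcohol into the iodide without touching the alkene geometry.

Step 17
Reactants: 26 (E)-tert-butyl[(5-iodo-3-methylpent-2-en-1-yl)oxy]diphenylsilane; 19 the silyl-protected hydroxymethyl enone
Product: 28 15,17-bis(tert-butyldiphenylsilyloxy)labda-7,13E-dien-9-ol (C9 epimers), via alkyllithium 27 (not isolated)
Conditions: 26 (1.5 equiv), t-BuLi (2.1 equiv per iodide), Et2O/pentane, −78 °C; then 19, −78 → −30 °C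
Reagents that add atoms: none
Why: Lithium–iodine exchange gives the primary alkyllithium, which adds 1,2 to the enone carbonyl (the quaternary C10 offers no α′-hydrogen for enolisation); the C9 configuration is irrelevant because C9 becomes sp2 in step 18.

Step 18
Reactants: 28 the tertiary allylic alcohol from step 17
Product: 29 15,17-bis(tert-butyldiphenylsilyloxy)labda-8,13E-dien-7-one
Conditions: [C5H5NH][CrO3Cl] (pyridinium chlorochromate, 3 equiv), 4 Å molecular sieves, CH2Cl2, rt
Reagents that add atoms: pyridinium chlorochromate, [O-][Cr](=O)(=O)Cl.c1cc[nH+]cc1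
Why: Dauben–Babler oxidative transposition, in which the tertiary chromate ester shifts [3,3] to C7 and is oxidised there, gives the transposed enone and brings the oxygen back to C7.

Step 19
Reactants: 29 the transposed enone from step 18
Product: 30 15,17-bis(tert-butyldiphenylsilyloxy)labda-8,13E-dien-7β-ol
Conditions: NaBH4, CeCl3·7H2O, MeOH, −40 °C
Reagents that add atoms: none
Why: Luche reduction is 1,2-selective, and hydride delivery along the axial (α) trajectory of the trans-fused enone should give the equatorial 7β-alcohol.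

Step 20
Reactants: 30 the 7β-allylic alcohol from step 19
Product: 33 15,17-bis(tert-butyldiphenylsilyloxy)labda-7,13E-diene, via sulfonylhydrazine 31 (not isolated), via allylic diazene 32 (not isolated)
Conditions: 2-nitrobenzenesulfonylhydrazide (NBSH), PPh3, DEAD, N-methylmorpholine, −30 °C; then 23 °C
Reagents that add atoms: none
Why: Mitsunobu displacement by NBSH inverts C7 to the 7α-sulfonylhydrazine, which loses sulfinic acid on warming, and the allylic diazene extrudes N2 in a retro-ene shift that delivers hydrogen to C9 on the same (α) face, creating the C7–C8 alkene and the 9α-H centre (allylic diazene rearrangement).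

Step 21
Reactants: 33 the bis-silyl ether from step 20
Product: 34 labda-7,13E-diene-15,17-diol
Conditions: Bu4NF (3 equiv), THF, rt
Reagents that add atoms: none
Why: Fluoride-induced desilylation cleaves both primary allylic TBDPS ethers without affecting either alkene.

Step 22
Reactants: 34 labda-7,13E-diene-15,17-diol
Product: 35 labda-7,13E-diene-15,17-diyl diacetate (target)
Conditions: Ac2O, pyridine, DMAP (cat.), CH2Cl2, rt
Reagents that add atoms: acetic anhydride, CC(=O)OC(C)=O
Why: DMAP-catalysed acylation of the two primary allylic alcohols gives the diacetate under conditions that cannot move the alkenes or epimerise C9.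

**Compound list**

1 | (R)-(−)-carvone | CC1=CC[C@@H](C(C)=C)CC1=O | starting material
2 | (5R)-5-(1-hydroperoxy-1-methoxyethyl)-2-methylcyclohex-2-en-1-one (epimers at the peroxyketal carbon) | CC1=CC[C@@H](C(C)(OC)OO)CC1=O | intermediate
3 | peracetate of 2, 1-methoxy-1-[(1R)-4-methyl-5-oxocyclohex-3-en-1-yl]ethyl ethaneperoxoate | CC1=CC[C@@H](C(C)(OC)OOC(C)=O)CC1=O | intermediate
4 | (R)-5-acetoxy-2-methylcyclohex-2-en-1-one | CC1=CC[C@@H](OC(C)=O)CC1=O | intermediate
5 | (R)-5-hydroxy-2-methylcyclohex-2-en-1-one | CC1=CC[C@@H](O)CC1=O | intermediate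
6 | (R)-5-(tert-butyldimethylsilyloxy)-2-methylcyclohex-2-en-1-one | CC1=CC[C@@H](O[Si](C)(C)C(C)(C)C)CC1=O | intermediate
7 | 1-methoxy-2-methyl-1-(trimethylsilyloxy)prop-1-ene | COC(O[Si](C)(C)C)=C(C)C | starting material
8 | allyl iodide | C=CCI | starting material
9 | methyl 2-[(1R,5R)-5-(tert-butyldimethylsilyloxy)-2-methyl-3-(trimethylsilyloxy)cyclohex-2-en-1-yl]-2-methylpropanoate | COC(=O)C(C)(C)[C@@H]1C[C@@H](O[Si](C)(C)C(C)(C)C)CC(O[Si](C)(C)C)=C1C | intermediate
10 | tris(dimethylamino)sulfonium enolate of the C9 ketone (enolate between C9 and C10) | COC(=O)C(C)(C)[C@@H]1C[C@@H](O[Si](C)(C)C(C)(C)C)CC([O-])=C1C.CN(C)[S+](N(C)C)N(C)C | intermediate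
11 | methyl 2-[(1R,2S,5R)-2-allyl-5-(tert-butyldimethylsilyloxy)-2-methyl-3-oxocyclohexyl]-2-methylpropanoate | C=CC[C@@]1(C)[C@H](C(C)(C)C(=O)OC)C[C@@H](O[Si](C)(C)C(C)(C)C)CC1=O | intermediate
12 | 2-allyl-5-(tert-butyldimethylsilyloxy)-3-(1-hydroxy-2-methylpropan-2-yl)-2-methylcyclohexan-1-ol (ring centres as in 11, carbinol epimers) | C=CC[C@@]1(C)[C@H](C(C)(C)CO)C[C@@H](O[Si](C)(C)C(C)(C)C)CC1O | intermediate
13 | 2-[2-allyl-5-(tert-butyldimethylsilyloxy)-2-methyl-3-oxocyclohexyl]-2-methylpropanal (ring centres as in 11) | C=CC[C@@]1(C)[C@H](C(C)(C)C=O)C[C@@H](O[Si](C)(C)C(C)(C)C)CC1=O | intermediate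
14 | 2-allyl-5-(tert-butyldimethylsilyloxy)-2-methyl-3-(2-methylbut-3-en-2-yl)cyclohexan-1-one (ring centres as in 11) | C=CC[C@@]1(C)[C@H](C(C)(C)C=C)C[C@@H](O[Si](C)(C)C(C)(C)C)CC1=O | intermediate
15 | (3R,4aS,8aS)-3-(tert-butyldimethylsilyloxy)-5,5,8a-trimethyl-3,4,4a,5,8,8a-hexahydronaphthalen-1(2H)-one | C[C@]12CC=CC(C)(C)[C@@H]1C[C@@H](O[Si](C)(C)C(C)(C)C)CC2=O | intermediate
16 | (3R,4aS,8aS)-3-(tert-butyldimethylsilyloxy)-5,5,8a-trimethyl-3,4,4a,5,6,7,8,8a-octahydronaphthalen-1(2H)-one | C[C@]12CCCC(C)(C)[C@@H]1C[C@@H](O[Si](C)(C)C(C)(C)C)CC2=O | intermediate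
17 | (4aS,8aS)-5,5,8a-trimethyl-4a,5,6,7,8,8a-hexahydronaphthalen-1(4H)-one | C[C@]12CCCC(C)(C)[C@@H]1CC=CC2=O | intermediate
18 | (4aS,8aS)-2-(hydroxymethyl)-5,5,8a-trimethyl-4a,5,6,7,8,8a-hexahydronaphthalen-1(4H)-one | C[C@]12CCCC(C)(C)[C@@H]1CC=C(CO)C2=O | intermediate
19 | (4aS,8aS)-2-[(tert-butyldiphenylsilyloxy)methyl]-5,5,8a-trimethyl-4a,5,6,7,8,8a-hexahydronaphthalen-1(4H)-one | C[C@]12CCCC(C)(C)[C@@H]1CC=C(CO[Si](c3ccccc3)(c3ccccc3)C(C)(C)C)C2=O | intermediate
20 | 4-(tert-butyldimethylsilyloxy)but-1-yne | C#CCCO[Si](C)(C)C(C)(C)C | starting material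
21 | (E)-[4-(tert-butyldimethylsilyloxy)-2-methylbut-1-en-1-yl]dimethylalane | C[Al](C)/C=C(\C)CCO[Si](C)(C)C(C)(C)C | intermediate
22 | lithium butyl[(E)-4-(tert-butyldimethylsilyloxy)-2-methylbut-1-en-1-yl]dimethylaluminate | [Li+].CCCC[Al-](C)(C)/C=C(\C)CCO[Si](C)(C)C(C)(C)C | intermediate
23 | (E)-5-(tert-butyldimethylsilyloxy)-3-methylpent-2-en-1-ol | OC/C=C(\C)CCO[Si](C)(C)C(C)(C)C | intermediate
24 | (E)-1-(tert-butyldiphenylsilyloxy)-5-(tert-butyldimethylsilyloxy)-3-methylpent-2-ene | CC(C)(C)[Si](c1ccccc1)(c1ccccc1)OC/C=C(\C)CCO[Si](C)(C)C(C)(C)C | intermediate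
25 | (E)-5-(tert-butyldiphenylsilyloxy)-3-methylpent-3-en-1-ol | CC(C)(C)[Si](c1ccccc1)(c1ccccc1)OC/C=C(\C)CCO | intermediate
26 | (E)-tert-butyl[(5-iodo-3-methylpent-2-en-1-yl)oxy]diphenylsilane | CC(C)(C)[Si](c1ccccc1)(c1ccccc1)OC/C=C(\C)CCI | intermediate
27 | [(E)-5-(tert-butyldiphenylsilyloxy)-3-methylpent-3-en-1-yl]lithium | [Li]CC/C(C)=C/CO[Si](c1ccccc1)(c1ccccc1)C(C)(C)C | intermediate
28 | 15,17-bis(tert-butyldiphenylsilyloxy)labda-7,13E-dien-9-ol (C9 epimers; 5α-H, 10β-methyl) | C[C@]12CCCC(C)(C)[C@@H]1CC=C(CO[Si](c3ccccc3)(c3ccccc3)C(C)(C)C)C2(O)CC/C(C)=C/CO[Si](c3ccccc3)(c3ccccc3)C(C)(C)C | intermediate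
29 | 15,17-bis(tert-butyldiphenylsilyloxy)labda-8,13E-dien-7-one | C[C@]12CCCC(C)(C)[C@@H]1CC(=O)C(CO[Si](c3ccccc3)(c3ccccc3)C(C)(C)C)=C2CC/C(C)=C/CO[Si](c3ccccc3)(c3ccccc3)C(C)(C)C | intermediate
30 | 15,17-bis(tert-butyldiphenylsilyloxy)labda-8,13E-dien-7β-ol | C[C@]12CCCC(C)(C)[C@@H]1C[C@H](O)C(CO[Si](c3ccccc3)(c3ccccc3)C(C)(C)C)=C2CC/C(C)=C/CO[Si](c3ccccc3)(c3ccccc3)C(C)(C)C | intermediate
31 | N-[15,17-bis(tert-butyldiphenylsilyloxy)labda-8,13E-dien-7α-yl]-2-nitrobenzenesulfonohydrazide | C[C@]12CCCC(C)(C)[C@@H]1C[C@@H](N(N)S(=O)(=O)c3ccccc3[N+](=O)[O-])C(CO[Si](c3ccccc3)(c3ccccc3)C(C)(C)C)=C2CC/C(C)=C/CO[Si](c3ccccc3)(c3ccccc3)C(C)(C)C | intermediate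
32 | 7α-diazenyl-15,17-bis(tert-butyldiphenylsilyloxy)labda-8,13E-diene | C[C@]12CCCC(C)(C)[C@@H]1C[C@@H](N=N)C(CO[Si](c3ccccc3)(c3ccccc3)C(C)(C)C)=C2CC/C(C)=C/CO[Si](c3ccccc3)(c3ccccc3)C(C)(C)C | intermediate
33 | 15,17-bis(tert-butyldiphenylsilyloxy)labda-7,13E-diene (9α-H) | C[C@]12CCCC(C)(C)[C@@H]1CC=C(CO[Si](c3ccccc3)(c3ccccc3)C(C)(C)C)[C@@H]2CC/C(C)=C/CO[Si](c3ccccc3)(c3ccccc3)C(C)(C)C | intermediate
34 | labda-7,13E-diene-15,17-diol | C[C@]12CCCC(C)(C)[C@@H]1CC=C(CO)[C@@H]2CC/C(C)=C/CO | intermediate
35 | labda-7,13E-diene-15,17-diyl diacetate, (5S,9R,10S) | CC(=O)OC/C=C(\C)CC[C@H]1C(COC(C)=O)=CC[C@H]2C(C)(C)CCC[C@]12C | target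

**Step count and risks**

Total: 22 steps. Longest linear sequence: 18 steps (steps 1–12 and 17–22); the side chain takes 4 steps (13–16).

Step 4. The conjugate addition may be slow at the crowded C4/C5 junction. After fluoride unmasking, proton transfer from product to enolate (followed by β-loss of silanolate from C7) or O-allylation may compete with C-allylation. The fallback sets out from 6 and returns at 11. The Me3SiOTf-catalysed addition of 7 is run as before but stopped at the silyl enol ether 9, which is isolated after a bicarbonate work-up. It is then allylated under neutral conditions with allyl methyl carbonate, Pd2(dba)3·CHCl3 and dppe in THF at 65 °C (Tsuji allylation of a silyl enol ether). Oxidative addition to zerovalent palladium and loss of CO2 give methoxide, which takes the trimethylsilyl group. The enolate is captured at once by the π-allyl complex of divalent palladium, again anti to the C5 substituent, so no free basic enolate accumulates. No compound outside the list is made (F0).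

Step 20. The Mitsunobu displacement at the allylic carbinol next to the tetrasubstituted alkene may be slow, so that the sulfonylhydrazide decomposes first or dehydration to a diene intervenes. The fallback sets out from 30 and returns at 33. Formylation with acetic formic anhydride and pyridine in CH2Cl2 at 0 °C should give 15,17-bis(tert-butyldiphenylsilyloxy)labda-8,13E-dien-7β-yl formate F1. Palladium-catalysed hydrogenolysis of this allylic formate (Pd(OAc)2, PBu3, dioxane, rt → 80 °C) ionises it anti, which places palladium on the α face. Decarboxylation gives a palladium hydride, which is delivered to the more substituted terminus C9 from that face, giving the same C7–C8 alkene and 9α-H.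

Step 11. Phosphine addition to the hindered bicyclic enone or the following aldol step may stall, or the adduct may react further with formaldehyde. The fallback sets out from 17 and returns at 18. α-Iodination with I2 and pyridine in CH2Cl2 should give (4aS,8aS)-2-iodo-5,5,8a-trimethyl-4a,5,6,7,8,8a-hexahydronaphthalen-1(4H)-one F2. Stille coupling with (tributylstannyl)methanol (Pd2(dba)3, AsPh3, CuI, NMP, 60 °C) then installs the hydroxymethyl group at C8.

**Further compounds**

F0 | step 4 | none | none
F1 | step 20 | 15,17-bis(tert-butyldiphenylsilyloxy)labda-8,13E-dien-7β-yl formate | C[C@]12CCCC(C)(C)[C@@H]1C[C@H](OC=O)C(CO[Si](c3ccccc3)(c3ccccc3)C(C)(C)C)=C2CC/C(C)=C/CO[Si](c3ccccc3)(c3ccccc3)C(C)(C)C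
F2 | step 11 | (4aS,8aS)-2-iodo-5,5,8a-trimethyl-4a,5,6,7,8,8a-hexahydronaphthalen-1(4H)-one | C[C@]12CCCC(C)(C)[C@@H]1CC=C(I)C2=O
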